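**Remarks before the route**

- Labdane numbering is used for all ring and chain atoms (C1–C20), including in the acyclic precursors.
- Assumption: the (1R,2S,5R)-8-phenylmenthyl ester is taken to steer the radical cyclisation into the 4S,5R,9S,10S series, by analogy with this auxiliary in oxidative cyclisations of 2-methyl-3-oxo esters that lead to the natural podocarpane configuration at C4, C5 and C10. If the sense were opposite, the (1S,2R,5S) alcohol would replace 14 and nothing else would change.
- Assumption: 1 and 30 are taken as purchasable.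

## Analysis of the target

Compound 32 is a normal-series labdane. It has a trans-fused decalin (ring A: C1–C5 and C10; ring B: C5–C10), an exocyclic C8=C17 methylene, and at C9 a two-carbon chain (C11, C12) ending at C13 of an α-substituted butenolide (C13=C14, C15H2–O, C16=O). The four stereocentres are contiguous: C4 (S), C5 (R), C10 (S) and C9 (S). C4 and C10 are quaternary; the C19 methoxycarbonyl on C4 and the C20 acetoxymethylene on C10 are both axial on the β face, 1,3-diaxial across ring A. H5 and H9 are α and the C9 side chain is equatorial. Sensitive groups are the 1,1-disubstituted alkene (acid moves it into the ring), the butenolide (base, nucleophiles, hydride), the primary acetate and the hindered methyl ester. The difficulty is the pair of quaternary centres carrying one-carbon groups at different oxidation levels (C19 acid level, C20 alcohol level). The C20 oxygen rules out the terpene pool and farnesyl-type building blocks. Three features are used here. C4 carries a methyl and an ester carbon next to the methylene C3, which is the imprint of an α-methyl β-keto ester radical. C8=C17 is what oxidative termination of a tertiary C8 radical leaves. The syn-diaxial pair C19/C20 is an opened 19,20-δ-lactone, which gives a chiral ester a way in and a way out.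

## Retrosynthetic reasoning

**C12–C13.** The butenolide is cut off last, at the sp3–sp2 bond C12–C13, giving iodide 29 and bromobutenolide 30 (Negishi coupling through alkylzinc 31). The butenolide would not survive the fluoride, silanolate and hydride steps, so it must come last. What is gained is a bicyclic core with only a two-carbon handle at C9.

**C20–OAc and C12–I.** Acetate 29 comes from iodo alcohol 28, and 28 from diol 27. The neopentyl C20 hydroxyl and the unhindered C12 hydroxyl differ enough in reactivity that no protecting group is needed between them.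

**C19–OMe and C20–OH as an opened lactone.** Diol ester 27 is the ring-opened, O-methylated form of 19,20-lactone 24. Going forward, the lactone is opened at the acyl carbon and the carboxylate is methylated. This view is chosen because the lactone is the one place where a chiral ester group on C19 can be removed under mild conditions.

**Lactone from the auxiliary ester.** Lactone 24 arises from ester 22 when both silyl ethers are cleaved. The C20 alkoxide (diol ester 23) attacks the 1,3-diaxial C19 ester and expels 8-phenylmenthol 14. The forward step replaces an ester cleavage that no external nucleophile would achieve at this crowded centre.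

**C3 oxygen.** Ester 22 comes from ketone 19 through tosylhydrazone 20 and its borane adduct 21. The C3 carbonyl is the price of the key step and is removed directly afterwards, before any alkoxide is generated near the non-enolisable β-keto ester.

**Key disconnection: C4–C5 and C9–C10.** Ketone 19 is cut into the acyclic β-keto ester 18. Both rings, all four stereocentres and the C8=C17 methylene come from one oxidative radical bicyclisation (trivalent manganese, divalent copper). It is cut here because C4 already has the substitution pattern of the radical and C8 that of the terminating centre. The precursor is an open chain with two stereodefined alkenes and no stereocentre except the auxiliary.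

**C3–C4.** β-Keto ester 18 comes from ethyl ester 13 and propanoate 16 (from 14 and 15) by Claisen condensation through enolate 17. The auxiliary enters with a three-carbon unit that also brings C4 and C18.

**C1–C2 and the C5=C10 geometry.** Ester 13 comes from allylic alcohol 10 and orthoester 11 by Johnson–Claisen rearrangement through ketene acetal 12. This is the only step that has to place the oxygenated C20 cis to C6, and a chair transition state does that reliably.

**C5–C10.** Alcohol 10 is the mono-silyl ether of diol 9, which comes from aldehyde 6 and 2-bromoallyl alcohol 7 through dilithio reagent 8. The C20 oxygen therefore comes with the building block and is never made by oxidation.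

**C6–C7 and C8–C9.** Aldehyde 6 comes from allylic alcohol 3 and vinyl ether 4 by Claisen rearrangement through 5, and 3 from aldehyde 1 and Grignard reagent 2. The E geometry of C8=C9, which later fixes C9, is set here.

## Alternatives that were turned down

**Alternative 1:** the textbook route.
- Disconnection: C1–C10 and C4–C5 by Robinson annulation.
- Forward key step: an amine-catalysed enantioselective annulation to the Wieland–Miescher-type enedione A1, whose angular benzyloxymethyl group becomes C20.
- Why turned down: the annulation sets only C10. C4 (methyl plus ester, ester axial), C5, C9 and the C8 methylene must then be built one at a time. The ring B ketone of A1 sits at C9, where the target needs the side chain, while the sp2 carbon is needed at C8, so a carbonyl transposition is required. The precursor of A1, a 1,3-dione with a β-alkoxy group on its central carbon, is prone to retro-aldol loss of the C20 unit. The count would be well over twenty steps.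

**Alternative 2:** biomimetic cationic cyclisation.
- Disconnection: C4–C5 and C9–C10, as in the chosen route, but polar.
- Forward key step: Lewis-acid opening of the (3S)-epoxide A2 with an allylsilane terminus, to give the bicyclic 3β-alcohol A3 with the C8=C17 methylene.
- Why turned down: the C4 cation would carry the oxygenated C19 carbon, which destabilises it inductively and offers an internal oxygen nucleophile. C19 must sit Z on a trisubstituted epoxide, which is laborious to make as one enantiomer. After the cyclisation, C3–OH must be removed and C19 raised by three oxidation levels and esterified. This is at least six steps more than the radical route for the same two bonds.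

**Alternative 3:** late C20–H oxidation.
- Disconnection: the C20–O bond.
- Forward key step: carboxyl-directed lactonisation of the C20 methyl group of the 19-oic acid A4 to the 19,20-lactone A5, then the same opening as in steps 12–14.
- Why turned down: A4 is a labdane of almost the full complexity and would need a supply of scarce natural acids or a synthesis of its own. Carboxylate-directed C–H activation by divalent palladium favours β C–H bonds (C18, C3, C5), not the δ methyl C20. A radical relay from the acid is not available because acyloxy radicals lose CO2. A relay from the C19 alcohol gives the 19,20-ether, and its oxidation to the lactone would not spare C8=C17 and the butenolide.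

Key step: step 8

## Route

Step 1
Reactants: 1 3-[(tert-butyldiphenylsilyl)oxy]propanal; 2 isopropenylmagnesium bromide
Product: 3 rac-5-[(tert-butyldiphenylsilyl)oxy]-2-methylpent-1-en-3-ol
Conditions: THF, −78 → 0 °C; sat. aq. NH4Cl
Reagents that add atoms: none
Why: Grignard 1,2-addition to an unhindered aldehyde. The carbinol carbon (later C9) is left racemic because the Claisen rearrangement of step 2 turns it into an sp2 carbon.

Step 2
Reactants: 3 rac-5-[(tert-butyldiphenylsilyl)oxy]-2-methylpent-1-en-3-ol; 4 ethyl vinyl ether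
Product: 6 (4E)-7-[(tert-butyldiphenylsilyl)oxy]-4-methylhept-4-enal, via allyl vinyl ether 5 (not isolated)
Conditions: 4 (solvent), Hg(OAc)2 (10 mol %), reflux; evaporation; then toluene, 140 °C, sealed tube
Reagents that add atoms: none
Why: Transvinylation under divalent mercury catalysis gives the allyl vinyl ether, which undergoes the aliphatic Claisen rearrangement through a chair with the silyloxyethyl group equatorial. This forms the C6–C7 bond, the C5 aldehyde and the E-configured C8=C9 alkene that later fixes C9.

Step 3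
Reactants: 6 (4E)-7-[(tert-butyldiphenylsilyl)oxy]-4-methylhept-4-enal; 7 2-bromoprop-2-en-1-ol
Product: 9 rac-(6E)-9-[(tert-butyldiphenylsilyl)oxy]-6-methyl-2-methylidenenon-6-ene-1,3-diol, via lithium 2-lithioprop-2-en-1-olate 8 (not isolated)
Conditions: 7 (2 equiv), t-BuLi (6 equiv), Et2O, −78 → 0 °C; then 6, −78 °C; sat. aq. NH4Cl
Reagents that add atoms: none
Why: Deprotonation and bromine–lithium exchange of 7 give the vinyllithium alkoxide, which adds to the aldehyde and forms the C5–C10 bond with the C20 oxygen already in place. The new carbinol centre is racemic and is erased in step 5.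

Step 4
Reactants: 9 rac-(6E)-9-[(tert-butyldiphenylsilyl)oxy]-6-methyl-2-methylidenenon-6-ene-1,3-diol
Product: 10 rac-(6E)-9-[(tert-butyldiphenylsilyl)oxy]-6-methyl-2-methylidene-1-[(triisopropylsilyl)oxy]non-6-en-3-ol
Conditions: i-Pr3SiCl (1.05 equiv), imidazole, CH2Cl2, 0 °C
Reagents that add atoms: chlorotriisopropylsilane CC(C)[Si](Cl)(C(C)C)C(C)C
Why: The bulky chlorosilane silylates the primary allylic hydroxyl much faster than the secondary one. The triisopropylsilyl ether should survive acetic acid in step 8 and is cleaved by fluoride in step 11.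

Step 5
Reactants: 10 rac-(6E)-9-[(tert-butyldiphenylsilyl)oxy]-6-methyl-2-methylidene-1-[(triisopropylsilyl)oxy]non-6-en-3-ol; 11 triethyl orthoacetate
Product: 13 ethyl (4Z,8E)-11-[(tert-butyldiphenylsilyl)oxy]-8-methyl-4-{[(triisopropylsilyl)oxy]methyl}undeca-4,8-dienoate, via ketene acetal 12 (not isolated)
Conditions: 11 (6 equiv), EtCO2H (5 mol %), 140 °C, EtOH distilled off
Reagents that add atoms: none
Why: Johnson–Claisen rearrangement: the ketene acetal rearranges through a chair with the C6 chain equatorial, so C6 ends trans to the new C1 methylene and cis to C20 (4Z by the sequence rule). The C1–C2 bond and the C3 ester form at the same time, and this alkene geometry is what step 8 translates into the trans ring fusion.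

Step 6
Reactants: 14 (1R,2S,5R)-5-methyl-2-(2-phenylpropan-2-yl)cyclohexan-1-ol (8-phenylmenthol); 15 propanoyl chloride
Product: 16 (1R,2S,5R)-8-phenylmenthyl propanoate
Conditions: pyridine, DMAP (cat.), CH2Cl2, 0 °C → rt
Reagents that add atoms: none
Why: DMAP-catalysed acylation of a hindered secondary alcohol with an acid chloride; the stereocentres of 14 are not touched.

Step 7
Reactants: 13 ethyl (4Z,8E)-11-[(tert-butyldiphenylsilyl)oxy]-8-methyl-4-{[(triisopropylsilyl)oxy]methyl}undeca-4,8-dienoate; 16 (1R,2S,5R)-8-phenylmenthyl propanoate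
Product: 18 (1R,2S,5R)-8-phenylmenthyl (6Z,10E)-13-[(tert-butyldiphenylsilyl)oxy]-2,10-dimethyl-3-oxo-6-{[(triisopropylsilyl)oxy]methyl}trideca-6,10-dienoate (both epimers at C4), via lithium enolate 17 (not isolated)
Conditions: 16 (2.2 equiv), LiN(i-Pr)2 (2.3 equiv), THF, −78 °C; then 13, −78 → −20 °C; sat. aq. NH4Cl
Reagents that add atoms: none
Why: Crossed Claisen condensation of a preformed, hindered ester enolate with an unhindered ethyl ester forms the C3–C4 bond; the second equivalent of enolate deprotonates the product and drives the reaction. Both C4 epimers are acceptable because step 8 passes through the planar C4 radical.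

Step 8
Reactants: 18 (1R,2S,5R)-8-phenylmenthyl (6Z,10E)-13-[(tert-butyldiphenylsilyl)oxy]-2,10-dimethyl-3-oxo-6-{[(triisopropylsilyl)oxy]methyl}trideca-6,10-dienoate
Product: 19 (1R,2S,5R)-8-phenylmenthyl 3-oxo-12-[(tert-butyldiphenylsilyl)oxy]-20-[(triisopropylsilyl)oxy]-13,14,15,16-tetranorlabd-8(17)-en-19-oate (4α-methyl; 4β-ester; 5α-H; 9α-H; 10β-CH2OSi)
Conditions: Mn(OAc)3·2H2O (2.2 equiv), Cu(OAc)2·H2O (1.0 equiv), degassed AcOH, 25 °C
Reagents that add atoms: none
Why: The manganese enolate of 18 gives, by inner-sphere electron transfer to trivalent manganese, the planar C4 radical, which adds to C5; the tertiary C10 radical so formed adds to C9, and Cu(OAc)2 captures the tertiary C8 radical as an alkylcopper species that loses a hydrogen of C17 to give the C8=C17 methylene. The closest known reaction type is the Mn(OAc)3/Cu(OAc)2 oxidative free-radical bicyclisation of 2-methyl-3-oxo-6,10-dienoates to trans-fused decalones with an exocyclic methylene, which is also known with 8-phenylmenthyl esters. Ring A closes 6-endo-trig (C4–C5 bond), favoured over 5-exo by the sp2 ketone carbon C3 in the tether and by the fully substituted C10, and ring B closes 6-endo-trig (C9–C10 bond) to the tertiary C8 radical. C5 and C10 follow from anti addition across the C5=C10 alkene, in which C1 and C6 are trans, through a chair–chair arrangement, which gives the trans ring fusion with the C20 methylene axial. C9 follows from the E geometry of C8=C9 in the chair, which puts C11 equatorial and on the same face as C20. C4 is set by the conformation of the radical in the chair transition state, with ester and ketone carbonyl groups anti, which leaves the methyl group equatorial and the ester axial, syn to C20. The absolute sense comes from the auxiliary, whose phenyl ring lies over one face of the C4 radical so that C5 bonds from the open face, and the minor diastereomer should be removable by chromatography or crystallisation at this stage. The step needs 6-endo selectivity, closure of the C10 radical before its oxidation (no more than one equivalent of the copper salt), and loss of hydrogen from C17 and not from C7 or C9, which the copper-mediated elimination secures by taking the least hindered β-hydrogen.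

Step 9
Reactants: 19 (1R,2S,5R)-8-phenylmenthyl 3-oxo-12-[(tert-butyldiphenylsilyl)oxy]-20-[(triisopropylsilyl)oxy]-13,14,15,16-tetranorlabd-8(17)-en-19-oate
Product: 20 C3 p-toluenesulfonylhydrazone of 19
Conditions: TsNHNH2 (1.5 equiv), pyridinium p-toluenesulfonate (cat.), EtOH, 70 °C
Reagents that add atoms: p-toluenesulfonyl hydrazide Cc1ccc(cc1)S(=O)(=O)NN
Why: Condensation of the C3 ketone with the sulfonyl hydrazide under mild acid catalysis. The hindered ester does not react and the weak acid should not move the exocyclic alkene.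

Step 10
Reactants: 20 C3 p-toluenesulfonylhydrazone of 19
Product: 22 (1R,2S,5R)-8-phenylmenthyl 12-[(tert-butyldiphenylsilyl)oxy]-20-[(triisopropylsilyl)oxy]-13,14,15,16-tetranorlabd-8(17)-en-19-oate, via N-boryl tosylhydrazine 21 (not isolated)
Conditions: catecholborane (3 equiv), CHCl3, 0 °C; then NaOAc·3H2O, 60 °C
Reagents that add atoms: none
Why: Hydride transfer from catecholborane to the C=N bond, then acetate-induced loss of sulfinate, gives a diazene that loses N2; the C3 carbonyl becomes a methylene without base or strong acid. Esters, silyl ethers and the alkene are inert to catecholborane at 0 °C.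

Step 11
Reactants: 22 (1R,2S,5R)-8-phenylmenthyl 12-[(tert-butyldiphenylsilyl)oxy]-20-[(triisopropylsilyl)oxy]-13,14,15,16-tetranorlabd-8(17)-en-19-oate
Product: 24 12-hydroxy-13,14,15,16-tetranorlabd-8(17)-en-19,20-olide (lactone between the C19 carbonyl and the C20 oxygen), via diol ester 23 (not isolated)
Conditions: Bu4NF (4 equiv), THF, rt → 50 °C
Reagents that add atoms: none
Why: Fluoride removes both silyl groups; the C20 alkoxide sits 1,3-diaxial to the C19 ester and closes the six-membered lactone by intramolecular transesterification, which expels the auxiliary alcohol 14 for reuse. The closure is driven by the proximity of the two axial groups and by relief of crowding at the ester.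

Step 12
Reactants: 24 12-hydroxy-13,14,15,16-tetranorlabd-8(17)-en-19,20-olide
Product: 27 methyl 12,20-dihydroxy-13,14,15,16-tetranorlabd-8(17)-en-19-oate, via potassium carboxylate 25 (not isolated), via silyl ether methyl ester 26 (not isolated)
Conditions: KOSiMe3 (1.3 equiv), THF, 40 °C; then MeI (5 equiv), DMF, rt; aq. citric acid (pH 5), 0 °C
Reagents that add atoms: potassium trimethylsilanolate C[Si](C)(C)[O-].[K+]; iodomethane CI
Why: The silanolate opens the lactone at the acyl carbon under anhydrous conditions and leaves the potassium carboxylate with C20 as its trimethylsilyl ether, so no alkoxide is present when MeI alkylates the carboxylate oxygen (SN2). The silyl ether is hydrolysed in the mildly acidic work-up; strong acid or base is avoided because 27 could close back to 24.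

Step 13
Reactants: 27 methyl 12,20-dihydroxy-13,14,15,16-tetranorlabd-8(17)-en-19-oate
Product: 28 methyl 20-hydroxy-12-iodo-13,14,15,16-tetranorlabd-8(17)-en-19-oate
Conditions: I2 (1.1 equiv), PPh3 (1.1 equiv), imidazole (2 equiv), CH2Cl2, 0 °C
Reagents that add atoms: iodine II
Why: Appel-type iodination: the unhindered C12 hydroxyl is displaced, while the neopentyl C20 hydroxyl next to the quaternary C10 cannot undergo the SN2 step.

Step 14
Reactants: 28 methyl 20-hydroxy-12-iodo-13,14,15,16-tetranorlabd-8(17)-en-19-oate
Product: 29 methyl 20-acetoxy-12-iodo-13,14,15,16-tetranorlabd-8(17)-en-19-oate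
Conditions: Ac2O (3 equiv), i-Pr2NEt, DMAP (cat.), CH2Cl2, 0 °C → rt
Reagents that add atoms: acetic anhydride CC(=O)OC(C)=O
Why: DMAP-catalysed acetylation of the neopentyl primary alcohol. A hindered amine base is used so that the primary iodide does not alkylate it.

Step 15
Reactants: 29 methyl 20-acetoxy-12-iodo-13,14,15,16-tetranorlabd-8(17)-en-19-oate; 30 3-bromofuran-2(5H)-one
Product: 32 methyl (4S,5R,9S,10S)-20-acetoxylabda-8(17),13-dien-16,15-olid-19-oate, via alkylzinc iodide 31 (not isolated)
Conditions: Zn dust (activated with BrCH2CH2Br and Me3SiCl), LiCl, THF, 35 °C; then 30, Pd(OAc)2 (4 mol %), SPhos (8 mol %), THF, rt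
Reagents that add atoms: none
Why: Zinc insertion into the primary C–I bond tolerates both esters, and Negishi sp3–sp2 coupling under zerovalent palladium catalysis joins C12 to C13 of the α-bromobutenolide without moving the C13=C14 bond. The butenolide is introduced last because it would not survive the fluoride, silanolate and hydride steps.

## Compound list

1 | 3-[(tert-butyldiphenylsilyl)oxy]propanal | O=CCCO[Si](c1ccccc1)(c1ccccc1)C(C)(C)C | starting material
2 | isopropenylmagnesium bromide | CC(=C)[Mg]Br | starting material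
3 | rac-5-[(tert-butyldiphenylsilyl)oxy]-2-methylpent-1-en-3-ol | C=C(C)C(O)CCO[Si](c1ccccc1)(c1ccccc1)C(C)(C)C | intermediate
4 | ethyl vinyl ether | C=COCC | starting material
5 | allyl vinyl ether of 3 (not isolated) | C=COC(CCO[Si](c1ccccc1)(c1ccccc1)C(C)(C)C)C(C)=C | intermediate
6 | (4E)-7-[(tert-butyldiphenylsilyl)oxy]-4-methylhept-4-enal | O=CCC/C(C)=C/CCO[Si](c1ccccc1)(c1ccccc1)C(C)(C)C | intermediate
7 | 2-bromoprop-2-en-1-ol | OCC(Br)=C | starting material
8 | lithium 2-lithioprop-2-en-1-olate (not isolated) | [Li]OCC([Li])=C | intermediate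
9 | rac-(6E)-9-[(tert-butyldiphenylsilyl)oxy]-6-methyl-2-methylidenenon-6-ene-1,3-diol | C=C(CO)C(O)CC/C(C)=C/CCO[Si](c1ccccc1)(c1ccccc1)C(C)(C)C | intermediate
10 | rac-(6E)-9-[(tert-butyldiphenylsilyl)oxy]-6-methyl-2-methylidene-1-[(triisopropylsilyl)oxy]non-6-en-3-ol | C=C(CO[Si](C(C)C)(C(C)C)C(C)C)C(O)CC/C(C)=C/CCO[Si](c1ccccc1)(c1ccccc1)C(C)(C)C | intermediate
11 | triethyl orthoacetate | CC(OCC)(OCC)OCC | starting material
12 | mixed ketene acetal of 10 (not isolated) | C=C(OCC)OC(CC/C(C)=C/CCO[Si](c1ccccc1)(c1ccccc1)C(C)(C)C)C(=C)CO[Si](C(C)C)(C(C)C)C(C)C | intermediate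
13 | ethyl (4Z,8E)-11-[(tert-butyldiphenylsilyl)oxy]-8-methyl-4-{[(triisopropylsilyl)oxy]methyl}undeca-4,8-dienoate | CCOC(=O)CC/C(CO[Si](C(C)C)(C(C)C)C(C)C)=C/CC/C(C)=C/CCO[Si](c1ccccc1)(c1ccccc1)C(C)(C)C | intermediate
14 | (1R,2S,5R)-5-methyl-2-(2-phenylpropan-2-yl)cyclohexan-1-ol (8-phenylmenthol) | CC(C)(c1ccccc1)[C@@H]1CC[C@@H](C)C[C@H]1O | starting material
15 | propanoyl chloride | CCC(Cl)=O | starting material
16 | (1R,2S,5R)-8-phenylmenthyl propanoate | CCC(=O)O[C@@H]1C[C@H](C)CC[C@H]1C(C)(C)c1ccccc1 | intermediate
17 | lithium enolate of 16 (not isolated) | CC=C(O[Li])O[C@@H]1C[C@H](C)CC[C@H]1C(C)(C)c1ccccc1 | intermediate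
18 | (1R,2S,5R)-8-phenylmenthyl (6Z,10E)-13-[(tert-butyldiphenylsilyl)oxy]-2,10-dimethyl-3-oxo-6-{[(triisopropylsilyl)oxy]methyl}trideca-6,10-dienoate | O=C(O[C@@H]1C[C@H](C)CC[C@H]1C(C)(C)c1ccccc1)C(C)C(=O)CC/C(CO[Si](C(C)C)(C(C)C)C(C)C)=C/CC/C(C)=C/CCO[Si](c1ccccc1)(c1ccccc1)C(C)(C)C | intermediate
19 | (1R,2S,5R)-8-phenylmenthyl 3-oxo-12-[(tert-butyldiphenylsilyl)oxy]-20-[(triisopropylsilyl)oxy]-13,14,15,16-tetranorlabd-8(17)-en-19-oate | C=C1CC[C@@H]2[C@](CO[Si](C(C)C)(C(C)C)C(C)C)(CCC(=O)[C@]2(C)C(=O)O[C@@H]3C[C@H](C)CC[C@H]3C(C)(C)c3ccccc3)[C@H]1CCO[Si](c1ccccc1)(c1ccccc1)C(C)(C)C | intermediate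
20 | C3 p-toluenesulfonylhydrazone of 19 | C=C1CC[C@@H]2[C@](CO[Si](C(C)C)(C(C)C)C(C)C)(CCC(=NNS(=O)(=O)c4ccc(C)cc4)[C@]2(C)C(=O)O[C@@H]3C[C@H](C)CC[C@H]3C(C)(C)c3ccccc3)[C@H]1CCO[Si](c1ccccc1)(c1ccccc1)C(C)(C)C | intermediate
21 | N-(1,3,2-benzodioxaborol-2-yl) tosylhydrazine at C3 (not isolated) | C=C1CC[C@@H]2[C@](CO[Si](C(C)C)(C(C)C)C(C)C)(CCC(N(NS(=O)(=O)c4ccc(C)cc4)B4Oc5ccccc5O4)[C@]2(C)C(=O)O[C@@H]3C[C@H](C)CC[C@H]3C(C)(C)c3ccccc3)[C@H]1CCO[Si](c1ccccc1)(c1ccccc1)C(C)(C)C | intermediate
22 | (1R,2S,5R)-8-phenylmenthyl 12-[(tert-butyldiphenylsilyl)oxy]-20-[(triisopropylsilyl)oxy]-13,14,15,16-tetranorlabd-8(17)-en-19-oate | C=C1CC[C@@H]2[C@](CO[Si](C(C)C)(C(C)C)C(C)C)(CCC[C@]2(C)C(=O)O[C@@H]3C[C@H](C)CC[C@H]3C(C)(C)c3ccccc3)[C@H]1CCO[Si](c1ccccc1)(c1ccccc1)C(C)(C)C | intermediate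
23 | (1R,2S,5R)-8-phenylmenthyl 12,20-dihydroxy-13,14,15,16-tetranorlabd-8(17)-en-19-oate (not isolated) | C=C1CC[C@@H]2[C@](CO)(CCC[C@]2(C)C(=O)O[C@@H]3C[C@H](C)CC[C@H]3C(C)(C)c3ccccc3)[C@H]1CCO | intermediate
24 | 12-hydroxy-13,14,15,16-tetranorlabd-8(17)-en-19,20-olide | C=C1CC[C@@H]2[C@@]3(COC(=O)[C@@]2(C)CCC3)[C@H]1CCO | intermediate
25 | potassium 12-hydroxy-20-[(trimethylsilyl)oxy]-13,14,15,16-tetranorlabd-8(17)-en-19-oate (not isolated) | C=C1CC[C@@H]2[C@](CO[Si](C)(C)C)(CCC[C@]2(C)C(=O)[O-])[C@H]1CCO.[K+] | intermediate
26 | methyl 12-hydroxy-20-[(trimethylsilyl)oxy]-13,14,15,16-tetranorlabd-8(17)-en-19-oate (not isolated) | C=C1CC[C@@H]2[C@](CO[Si](C)(C)C)(CCC[C@]2(C)C(=O)OC)[C@H]1CCO | intermediate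
27 | methyl 12,20-dihydroxy-13,14,15,16-tetranorlabd-8(17)-en-19-oate | C=C1CC[C@@H]2[C@](CO)(CCC[C@]2(C)C(=O)OC)[C@H]1CCO | intermediate
28 | methyl 20-hydroxy-12-iodo-13,14,15,16-tetranorlabd-8(17)-en-19-oate | C=C1CC[C@@H]2[C@](CO)(CCC[C@]2(C)C(=O)OC)[C@H]1CCI | intermediate
29 | methyl 20-acetoxy-12-iodo-13,14,15,16-tetranorlabd-8(17)-en-19-oate | C=C1CC[C@@H]2[C@](COC(C)=O)(CCC[C@]2(C)C(=O)OC)[C@H]1CCI | intermediate
30 | 3-bromofuran-2(5H)-one | BrC1=CCOC1=O | starting material
31 | alkylzinc iodide from 29 (not isolated) | C=C1CC[C@@H]2[C@](COC(C)=O)(CCC[C@]2(C)C(=O)OC)[C@H]1CC[Zn]I | intermediate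
32 | methyl (4S,5R,9S,10S)-20-acetoxylabda-8(17),13-dien-16,15-olid-19-oate (CNP0104712.1) | C=C1CC[C@@H]2[C@](COC(C)=O)(CCC[C@]2(C)C(=O)OC)[C@H]1CCC1=CCOC1=O | target

## Step count and risk

Total: 15 steps. Longest linear sequence: 14 steps (steps 1–5 and 7–15, from 1); step 6 is a one-step side branch.

**Step 8 (key step).** Most likely to go wrong: incomplete facial discrimination by the auxiliary at 25 °C (acetic acid cannot be cooled further), and oxidation of the monocyclic C10 radical by the copper salt before ring B closes. Fallback, from 18 and back at 19: NaH and then PhSeCl at −78 °C would give the α-phenylselanyl β-keto ester F1. Irradiation in toluene at −78 °C would start a phenylselanyl group-transfer radical bicyclisation, with the same auxiliary and the same two 6-endo closures but no oxidant and a much lower temperature, giving the C8 phenylselenide F2. H2O2/pyridine would then form the selenoxide, whose syn elimination on the chair can only reach the hydrogens of C17, and so gives 19.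

**Step 11.** Most likely to go wrong: after desilylation the C20 alkoxide adds reversibly to the crowded ester but fails to expel the hindered alkoxide of 14, so the reaction stalls at 23. Fallback, from 22 and back at 27: LiAlH4 in THF at reflux would cleave the ester reductively to the C19 primary alcohol F7 (14 is recovered, the silyl ethers stay). Dess–Martin periodinane would give the aldehyde F8, NaClO2/NaH2PO4/2-methyl-2-butene (Pinnick oxidation) the acid F9, and Me3SiCHN2 the methyl ester F10. Bu4NF then removes both silyl groups to give 27.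

**Step 9 (with step 10).** Most likely to go wrong: slow or incomplete hydrazone formation at the neopentyl C3 ketone beside the quaternary C4. Fallback, from 19 and back at 22: NaBH4 in MeOH would give the C3 alcohol F5; 1,1'-thiocarbonyldiimidazole with DMAP in hot toluene would give the imidazolyl thiocarbonate F6; Bu3SnH/AIBN (Barton–McCombie deoxygenation) would give 22. The C3 radical is remote from the alkene.

**Step 7.** Most likely to go wrong: proton transfer from 13 to enolate 17 and self-condensation, giving low conversion and wasting the auxiliary ester. Fallback, from 13 and back at 18: i-Bu2AlH at −78 °C would give the aldehyde F3; aldol addition of 17 (1.1 equiv) would give the β-hydroxy ester F4 as a mixture of diastereomers; Dess–Martin periodinane would oxidise it to 18.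

**Step 13.** Most likely to go wrong: activation of the neopentyl C20 hydroxyl as well, followed by attack of the C19 ester oxygen and ring closure back to a 19,20-lactone with loss of the methyl group. Fallback, from 27 and back at 29: Ac2O/DMAP would give the diacetate F11; K2CO3 in MeOH at 0 °C would cleave the unhindered C12 acetate much faster than the neopentyl one, giving the C12 alcohol F12; the same iodination, now with C20 blocked, would give 29.

**Step 15.** Most likely to go wrong: sluggish zinc insertion or protodezincation, and decomposition of the bromobutenolide before cross-coupling. Fallback, from 29 and back at 32: alkylation of the lithium enolate of 3-(phenylsulfanyl)dihydrofuran-2(3H)-one (LiN(SiMe3)2, THF/DMPU, −78 → −20 °C) with iodide 29 would give the α-phenylsulfanyl lactone F13. mCPBA at −78 °C would oxidise sulfur selectively to the sulfoxide F14. Heating in toluene at 110 °C would give 32 by syn elimination into the lactone ring.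

## Further compounds

F1 | step 8 | (1R,2S,5R)-8-phenylmenthyl (6Z,10E)-13-[(tert-butyldiphenylsilyl)oxy]-2,10-dimethyl-3-oxo-2-(phenylselanyl)-6-{[(triisopropylsilyl)oxy]methyl}trideca-6,10-dienoate | O=C(O[C@@H]1C[C@H](C)CC[C@H]1C(C)(C)c1ccccc1)C(C)([Se]c1ccccc1)C(=O)CC/C(CO[Si](C(C)C)(C(C)C)C(C)C)=C/CC/C(C)=C/CCO[Si](c1ccccc1)(c1ccccc1)C(C)(C)C
F2 | step 8 | (1R,2S,5R)-8-phenylmenthyl 3-oxo-8-(phenylselanyl)-12-[(tert-butyldiphenylsilyl)oxy]-20-[(triisopropylsilyl)oxy]-13,14,15,16-tetranorlabdan-19-oate | CC1([Se]c4ccccc4)CC[C@@H]2[C@](CO[Si](C(C)C)(C(C)C)C(C)C)(CCC(=O)[C@]2(C)C(=O)O[C@@H]3C[C@H](C)CC[C@H]3C(C)(C)c3ccccc3)[C@H]1CCO[Si](c1ccccc1)(c1ccccc1)C(C)(C)C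
F3 | step 7 | (4Z,8E)-11-[(tert-butyldiphenylsilyl)oxy]-8-methyl-4-{[(triisopropylsilyl)oxy]methyl}undeca-4,8-dienal | O=CCC/C(CO[Si](C(C)C)(C(C)C)C(C)C)=C/CC/C(C)=C/CCO[Si](c1ccccc1)(c1ccccc1)C(C)(C)C
F4 | step 7 | (1R,2S,5R)-8-phenylmenthyl (6Z,10E)-13-[(tert-butyldiphenylsilyl)oxy]-3-hydroxy-2,10-dimethyl-6-{[(triisopropylsilyl)oxy]methyl}trideca-6,10-dienoate | O=C(O[C@@H]1C[C@H](C)CC[C@H]1C(C)(C)c1ccccc1)C(C)C(O)CC/C(CO[Si](C(C)C)(C(C)C)C(C)C)=C/CC/C(C)=C/CCO[Si](c1ccccc1)(c1ccccc1)C(C)(C)C
F5 | step 9 | (1R,2S,5R)-8-phenylmenthyl 3-hydroxy-12-[(tert-butyldiphenylsilyl)oxy]-20-[(triisopropylsilyl)oxy]-13,14,15,16-tetranorlabd-8(17)-en-19-oate | C=C1CC[C@@H]2[C@](CO[Si](C(C)C)(C(C)C)C(C)C)(CCC(O)[C@]2(C)C(=O)O[C@@H]3C[C@H](C)CC[C@H]3C(C)(C)c3ccccc3)[C@H]1CCO[Si](c1ccccc1)(c1ccccc1)C(C)(C)C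
F6 | step 9 | O-(imidazol-1-ylthiocarbonyl) derivative of F5 at C3 | C=C1CC[C@@H]2[C@](CO[Si](C(C)C)(C(C)C)C(C)C)(CCC(OC(=S)n4ccnc4)[C@]2(C)C(=O)O[C@@H]3C[C@H](C)CC[C@H]3C(C)(C)c3ccccc3)[C@H]1CCO[Si](c1ccccc1)(c1ccccc1)C(C)(C)C
F7 | step 11 | 12-[(tert-butyldiphenylsilyl)oxy]-20-[(triisopropylsilyl)oxy]-13,14,15,16-tetranorlabd-8(17)-en-19-ol | C=C1CC[C@@H]2[C@](CO[Si](C(C)C)(C(C)C)C(C)C)(CCC[C@]2(C)CO)[C@H]1CCO[Si](c1ccccc1)(c1ccccc1)C(C)(C)C
F8 | step 11 | 12-[(tert-butyldiphenylsilyl)oxy]-20-[(triisopropylsilyl)oxy]-13,14,15,16-tetranorlabd-8(17)-en-19-al | C=C1CC[C@@H]2[C@](CO[Si](C(C)C)(C(C)C)C(C)C)(CCC[C@]2(C)C=O)[C@H]1CCO[Si](c1ccccc1)(c1ccccc1)C(C)(C)C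
F9 | step 11 | 12-[(tert-butyldiphenylsilyl)oxy]-20-[(triisopropylsilyl)oxy]-13,14,15,16-tetranorlabd-8(17)-en-19-oic acid | C=C1CC[C@@H]2[C@](CO[Si](C(C)C)(C(C)C)C(C)C)(CCC[C@]2(C)C(=O)O)[C@H]1CCO[Si](c1ccccc1)(c1ccccc1)C(C)(C)C
F10 | step 11 | methyl 12-[(tert-butyldiphenylsilyl)oxy]-20-[(triisopropylsilyl)oxy]-13,14,15,16-tetranorlabd-8(17)-en-19-oate | C=C1CC[C@@H]2[C@](CO[Si](C(C)C)(C(C)C)C(C)C)(CCC[C@]2(C)C(=O)OC)[C@H]1CCO[Si](c1ccccc1)(c1ccccc1)C(C)(C)C
F11 | step 13 | methyl 12,20-diacetoxy-13,14,15,16-tetranorlabd-8(17)-en-19-oate | C=C1CC[C@@H]2[C@](COC(C)=O)(CCC[C@]2(C)C(=O)OC)[C@H]1CCOC(C)=O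
F12 | step 13 | methyl 20-acetoxy-12-hydroxy-13,14,15,16-tetranorlabd-8(17)-en-19-oate | C=C1CC[C@@H]2[C@](COC(C)=O)(CCC[C@]2(C)C(=O)OC)[C@H]1CCO
F13 | step 15 | methyl 20-acetoxy-13-(phenylsulfanyl)labd-8(17)-en-16,15-olid-19-oate | C=C1CC[C@@H]2[C@](COC(C)=O)(CCC[C@]2(C)C(=O)OC)[C@H]1CCC1(Sc3ccccc3)CCOC1=O
F14 | step 15 | methyl 20-acetoxy-13-(phenylsulfinyl)labd-8(17)-en-16,15-olid-19-oate | C=C1CC[C@@H]2[C@](COC(C)=O)(CCC[C@]2(C)C(=O)OC)[C@H]1CCC1(S(=O)c3ccccc3)CCOC1=O
A1 | alternative 1 | (S)-8a-[(benzyloxy)methyl]-3,4,8,8a-tetrahydronaphthalene-1,6(2H,7H)-dione | O=C1CCCC2=CC(=O)CC[C@]12COCc1ccccc1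
A2 | alternative 2 | acyclic (3S)-3,4-epoxide with C19 and C20 as benzyloxymethyl groups, C17 as trimethylsilylmethyl on the Z-C8=C9 alkene and C12 as the tert-butyldiphenylsilyl ether | CC(C)(C)[Si](c1ccccc1)(c1ccccc1)OCC/C=C(C[Si](C)(C)C)/CC/C=C(COCc1ccccc1)/CC[C@@H]1O[C@]1(C)COCc1ccccc1
A3 | alternative 2 | 19,20-bis(benzyloxy)-12-[(tert-butyldiphenylsilyl)oxy]-13,14,15,16-tetranorlabd-8(17)-en-3β-ol | C=C1CC[C@@H]2[C@](COCc3ccccc3)(CC[C@H](O)[C@]2(C)COCc3ccccc3)[C@H]1CCO[Si](c1ccccc1)(c1ccccc1)C(C)(C)C
A4 | alternative 3 | labda-8(17),13-dien-16,15-olid-19-oic acid | C=C1CC[C@@H]2[C@](C)(CCC[C@]2(C)C(=O)O)[C@H]1CCC1=CCOC1=O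
A5 | alternative 3 | labda-8(17),13-diene-16,15:19,20-diolide | C=C1CC[C@@H]2[C@@]3(COC(=O)[C@@]2(C)CCC3)[C@H]1CCC1=CCOC1=O
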